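Two things are asked about the flasks below, which differ in their charge of L: how much Z stands at the end of each, and how that amount runs from flask to flask.

the same everywhere: X 1.9 M
- ochre: L 0.15 equiv; run made earlier
- red: L 0.90 equiv; run made earlier
- north-east: L 0.100 equiv; time 10 h
- south-east: L 0.200 equiv; time 10 h
- north: L 0.400 equiv; time 10 h
- south-west: L 0.800 equiv; time 10 h

- amount of Z at the end, in percent of the X charged for north-east, south-east, north, south-west, in this order
- the course of these numbers from the first flask to the last (falls, then rises / falls all the way / rises all the way / rises, then falls / hardly changes)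

- in percentages every species weighs as the X in it: one Q counts as two
- on the list of suspects stand: X -> Z; L -> J; Z + J -> G; 2 Z -> Q; G -> E; G -> D
- "hardly changes" means that all values lie within two and a half points (for a concentration: within two and a half percent of the largest)

| run | time / h | Z / % | G / % |
|---|---|---|---|
| ochre | 1.00 | 94.2 | 2.1 |
| ochre | 2.00 | 92.0 | 5.8 |
| ochre | 3.00 | 85.8 | 4.7 |
| ochre | 4.00 | 83.3 | 5.5 |
| ochre | 5.00 | 78.3 | 4.5 |
| red | 0.417 | 69.6 | 2.9 |
| red | 1.33 | 76.9 | 16.8 |
| red | 2.50 | 60.7 | 24.6 |
| red | 4.00 | 46.4 | 23.7 |
| red | 5.00 | 41.9 | 19.0 |

(each reading ± 1 percentage point)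

I read the red table downward. Z falls at 0.138 /h of the charge from 1.33 h to 2.50 h, then at 0.0953 /h, then at 0.0450 /h. The ochre column loses Z at 0.0435 /h from 2.00 h to 4.00 h, slower than red, so I tie the fall to J and take J as already out in the first red interval.

I write the loss as κ·Z·J, with amounts as fractions of the X charged. In that red interval Z averages 68.8%. Counting every missing Z as spent J leaves J at 58.8%, and so κ is 0.342 /h.

Freezing Z makes J decay pseudo-first-order. At the ochre Z of 5.00 h its time constant is 3.73 h. I call this the trap time, one over κ times Z.

By this reckoning ochre at 5.00 h has spent J worth 11.1% of the charge, and the remaining 10.6% of missing Z I give to dimerisation into Q. Carrying that second-order loss to 10 h leaves 80.8%. Taking off the J of north-east gives my 71.5%. For the other flasks I commit only to a fall with each added L, since the red Z of 41.9% at 5.00 h lies far below the ochre Z I froze.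

The forecast gives 67%, 62%, 51%, 28% and falls all the way, on “slow release of J from L”. There I differ, and my north-east figure stands higher.

The flasks give 73.8%, 66.8%, 53.3%, 29.9%: falls all the way.

    X → Z (k = 0.0520 /min)
    L → J (k = 0.0590 /min)
    Z + J → G (k = 0.00290 /M/min)
    2 Z → Q (k = 1.10 × 10⁻⁴ /M/min)
    G → E (k = 0.00620 /min)
    G → D (k = 9.40 × 10⁻⁶ /min)

In north-east the half-life of Z through J is 39 h at 0.223 h, longer than the 10 h of the run, while J goes from 0.0489 M at 5.00 h to 0.0134 M at 10.0 h. That is a time constant of 3.86 h, against the trap time of 3.73 h reckoned at the ochre Z. In south-west J goes from 0.575 M to 0.315 M over the same hours, a time constant of 8.32 h, against a trap time of 7.77 h at the mean of that flask's Z at these two times, and Z there ends at 29.9%.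

Readings and results are calculated with constants of no real substance, noise included.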